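**Retrosynthetic overview**

1. Argophyllone B ⇐ face-selective epoxidation of the E-C1=C10 alkene of 33. The α-methylene lactone comes from a C12 acetal carried on C7 (cyclic acetal to O6, methylenation, oxidation). The C8 angelate comes from C8–OH, which comes from C8–Si (Tamao oxidation).
2. The ten-membered carbocycle ⇐ anionic oxy-Cope ring expansion of the trans-1,2-dialkenylcyclohexanol 17 (forms C8–C9, cleaves C1–C6). The strategy rests on C6 (the lactone carbinol carbon, at ketone level) and the E-C1=C10 alkene lying 1,5 across the ring (C6–C7–C8–C9–C10=C1), a cyclodec-5-enone pattern.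
3. The alkenyl arm of 17 already carries C11–C12 on C7 and silicon on C8. The rearrangement sets C8 and the planar chirality of the C6=C7 enol ether; outer-face protonation converts that into C7 (an E ring enolate can only be attacked on its outer face, so hydrogen, not carbon, must enter last). O8 then directs C6 (Evans–Tishchenko).
4. 17 ⇐ ketone 10 + silylalkyne 14 (titanium–alkyne complex). 10 ⇐ quinone monoketal 1 by Rh-catalysed asymmetric vinyl addition (C4), iodination/Suzuki isopropenylation and CuH reduction.
5. Ring order: cyclohexane (from 1) → ten-membered carbocycle (step 9) → five-membered O6–C12 ring (step 13, lactone in step 18) → epoxide (step 20).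

Key step: step 9

Remark: germacrane numbering of the target is used for all ring-expanded intermediates (ring C1–C10, lactone carbons C11–C13, C14 methyl, C15 hydroxymethyl); dienone 1 and alkyne 11 are assumed to be purchasable.

**Route**

Step 1
Reactants: 1 1,4-dioxaspiro[4.5]deca-6,9-dien-8-one; 2 potassium vinyltrifluoroborate
Product: 3 (S)-6-vinyl-1,4-dioxaspiro[4.5]dec-9-en-8-one
Conditions: [Rh(cod)2]BF4 (cat.), (S)-BINAP, Et3N, toluene/H2O, rt; 1 in excess
Reagents that add atoms: none
Why: Hayashi–Miyaura rhodium-catalysed asymmetric 1,4-addition desymmetrises the dienone; the (S)-BINAP–Rh alkenyl species should add next to the ketal on the face that gives (S)-C4 (the sense known for cyclohexenones), and excess dienone suppresses double addition.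

Step 2
Reactants: 3 (S)-6-vinyl-1,4-dioxaspiro[4.5]dec-9-en-8-one
Product: 5 (S)-6-(hydroxymethyl)-1,4-dioxaspiro[4.5]dec-9-en-8-one, via C15 aldehyde 4 (not isolated)
Conditions: O3, CH2Cl2/MeOH, −78 °C (Sudan Red end-point); Me2S; then NaBH4, −78 → −40 °C
Reagents that add atoms: ozone, [O-][O+]=O
Why: Ozonolysis should cleave the electron-rich vinyl group in preference to the electron-poor enone alkene, and low-temperature borohydride reduction should take the aldehyde before the conjugated ketone and before the α-centre C4 can epimerise.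

Step 3
Reactants: 5 (S)-6-(hydroxymethyl)-1,4-dioxaspiro[4.5]dec-9-en-8-one
Product: 6 (S)-6-[(tert-butyldiphenylsilyloxy)methyl]-1,4-dioxaspiro[4.5]dec-9-en-8-one
Conditions: TBDPSCl, imidazole, DMF, 0 °C → rt
Reagents that add atoms: tert-butyl(chloro)diphenylsilane, CC(C)(C)[Si](Cl)(c1ccccc1)c1ccccc1
Why: Standard silylation of a primary alcohol; the TBDPS ether is chosen to survive the mild aqueous acid of step 16.

Step 4
Reactants: 6 (S)-6-[(tert-butyldiphenylsilyloxy)methyl]-1,4-dioxaspiro[4.5]dec-9-en-8-one
Product: 7 (S)-6-[(tert-butyldiphenylsilyloxy)methyl]-9-iodo-1,4-dioxaspiro[4.5]dec-9-en-8-one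
Conditions: I2, pyridine, CH2Cl2, 0 °C → rt
Reagents that add atoms: iodine, II
Why: Johnson α-iodination of an enone (pyridine conjugate addition, iodination of the enolate, elimination) marks C1 regiospecifically for the isopropenyl group.

Step 5
Reactants: 7 (S)-6-[(tert-butyldiphenylsilyloxy)methyl]-9-iodo-1,4-dioxaspiro[4.5]dec-9-en-8-one; 8 isopropenylboronic acid pinacol ester
Product: 9 (S)-6-[(tert-butyldiphenylsilyloxy)methyl]-9-(prop-1-en-2-yl)-1,4-dioxaspiro[4.5]dec-9-en-8-one
Conditions: Pd(dppf)Cl2 (cat.), K3PO4, THF/H2O, 45 °C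
Reagents that add atoms: none
Why: Suzuki–Miyaura coupling of an α-iodoenone with an alkenylboronate is reliable and attaches C10 (with C9 and C14) to C1.

Step 6
Reactants: 9 (S)-6-[(tert-butyldiphenylsilyloxy)methyl]-9-(prop-1-en-2-yl)-1,4-dioxaspiro[4.5]dec-9-en-8-one
Product: 10 (6S,9R)-6-[(tert-butyldiphenylsilyloxy)methyl]-9-(prop-1-en-2-yl)-1,4-dioxaspiro[4.5]decan-8-one (trans)
Conditions: [(Ph3P)CuH]6, H2O (2 equiv), toluene, rt
Reagents that add atoms: none
Why: Copper hydride 1,4-reduction (Stryker's reagent) takes the enone and leaves isolated alkenes; α-protonation of the copper enolate gives the deconjugated ketone with the isopropenyl group equatorial and trans to the C4 substituent (axial protonation, also the thermodynamic epimer), and any cis epimer should converge on brief treatment with DBU at 0 °C.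

Step 7
Reactants: 11 4,4-dimethoxybut-1-yne
Product: 14 (4,4-dimethoxybut-1-yn-1-yl)(isopropoxy)diphenylsilane, via lithium acetylide 12 (not isolated), via alkynylchlorosilane 13 (not isolated)
Conditions: n-BuLi, THF, −78 °C; added to Ph2SiCl2 (1.5 equiv), −78 → 0 °C; then i-PrOH, Et3N, 0 °C
Reagents that add atoms: dichlorodiphenylsilane, Cl[Si](Cl)(c1ccccc1)c1ccccc1; propan-2-ol, CC(C)O
Why: Silylation of a lithium acetylide followed by alcoholysis of the remaining Si–Cl bond gives an alkoxydiphenylsilyl group, which is chromatography-stable and oxidisable later under mild Tamao conditions without touching the C1=C10 alkene.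

Step 8
Reactants: 10 (6S,9R)-ketone; 14 (4,4-dimethoxybut-1-yn-1-yl)(isopropoxy)diphenylsilane
Product: 17 (6S,8R,9R)-8-{(E)-4,4-dimethoxy-1-[isopropoxy(diphenyl)silyl]but-1-en-2-yl}-6-[(tert-butyldiphenylsilyloxy)methyl]-9-(prop-1-en-2-yl)-1,4-dioxaspiro[4.5]decan-8-ol, via titanium alkyne complex 15 (not isolated), via oxatitanacyclopentene 16 (not isolated)
Conditions: Ti(O-i-Pr)4, i-PrMgCl (2 equiv), 14, Et2O, −78 → −50 °C; then 10, −50 → −30 °C; aq. NH4Cl
Reagents that add atoms: none
Why: Addition of a low-valent titanium alkoxide–alkyne complex to a ketone forms the C6–C7 bond at the alkyne carbon remote from silicon and, after protonolysis of the Ti–C8 bond, delivers C6 and H cis (silicon trans to C6, cis to C11); the bulky reagent should attack the ketone equatorially, giving the trans-dialkenyl carbinol with axial OH.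

Step 9
Reactants: 17 trans-dialkenyl carbinol
Product: 20 (4S,8R)-C6 trimethylsilyl enol ether of the ten-membered ring [ring-E C6=C7 with O cis to C8; C7–CH2CH(OMe)2; C8–SiPh2(O-i-Pr); E-C1=C10; C3 ethylene ketal; C4–CH2OTBDPS], via potassium alkoxide 18 (not isolated), via potassium enolate 19 (not isolated)
Conditions: KH, 18-crown-6, THF, 0 °C → rt; then TMSCl, Et3N, −78 °C
Reagents that add atoms: chlorotrimethylsilane, C[Si](C)(C)Cl
Why: The potassium alkoxide 18 undergoes an alkoxide-accelerated [3,3]-sigmatropic shift (anionic oxy-Cope rearrangement of a trans-1,2-dialkenylcyclohexanol, the known route to (E)-cyclodec-5-enones) that forms C8–C9 and cleaves C1–C6, and the enolate 19 is O-silylated. The ten-membered ring is not closed by cyclisation but arises by ring expansion of the cyclohexane through a chair transition state in which both alkenyl groups are equatorial on the ring. C8 is the one new stereocentre: silicon is trans to C6 on C7=C8 and therefore equatorial in the chair, so C9 bonds to one face of C8 and the configuration of C1/C6 is relayed to C8 (8R). The same chair fixes the E geometry of C1=C10 and the ring-E, Z(O) geometry of the tetrasubstituted C6=C7 enolate, which is planar-chiral and cannot turn through the ring because C7 carries C11. The step needs chair over boat and no silyl shift or fragmentation of the alkoxide; the trans-diequatorial alkenyl groups, the E-silyl terminus (out of reach of the alkoxide) and irreversible enolate formation secure this.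

Step 10
Reactants: 20 C6 trimethylsilyl enol ether
Product: 21 (4S,7S,8R)-7-(2,2-dimethoxyethyl)-8-[isopropoxy(diphenyl)silyl]-4-[(tert-butyldiphenylsilyloxy)methyl]-10-methylcyclodec-1(10)E-en-6-one 3-ethylene ketal
Conditions: TBAF, AcOH, THF, −78 °C
Reagents that add atoms: none
Why: Fluoride-triggered protodesilylation is a kinetic enolate protonation without an oxocarbenium ion; the planar-chiral enol ether exposes only its outer face, so the proton enters anti to the transannular C8–C9 bond and H-7 ends cis to H-8 (C7 set).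

Step 11
Reactants: 21 β-silyl ketone
Product: 22 (4S,7R,8R)-8-hydroxy ketone [C8–OH in place of silicon, otherwise as 21]
Conditions: 30% H2O2, KF, KHCO3, THF/MeOH, 0 °C → rt; crude used directly
Reagents that add atoms: hydrogen peroxide, OO
Why: Tamao oxidation of an alkoxysilane (β-silyl ketone to aldol) proceeds with retention at C8 under weakly basic, non-electrophilic conditions that should spare the C1=C10 alkene, the silyl ether, both acetals and the C7 centre.

Step 12
Reactants: 22 8-hydroxy ketone
Product: 23 (4S,6R,7S,8R)-8-acetoxy-6-hydroxy compound [1,3-anti C6–OH/C8–OAc]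
Conditions: SmI2 (30 mol%), MeCHO (8 equiv), THF, −10 °C
Reagents that add atoms: acetaldehyde, CC=O
Why: Evans–Tishchenko reduction: hydride is transferred within the samarium-bound O8 hemiacetal through a six-membered chair to C6, giving the 1,3-anti carbinol (H-6 trans to H-7) and leaving O8 as its acetate, so the two secondary oxygens are differentiated in the same step.

Step 13
Reactants: 23 8-acetoxy-6-hydroxy compound
Product: 24 6,12-cyclic methyl acetal (trans-fused 2-methoxytetrahydrofuran, C12 anomers), 8-acetate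
Conditions: PPTS (cat.), CH2Cl2, 4 Å MS, rt
Reagents that add atoms: none
Why: Acid-catalysed intramolecular transacetalisation by the only free hydroxyl (C6–OH, 5-exo onto the C12 oxocarbenium ion) masks the future lactone as a cyclic acetal; the new C12 centre is later destroyed, so the anomer mixture is harmless.

Step 14
Reactants: 24 cyclic methyl acetal 8-acetate
Product: 25 cyclic methyl acetal with free C8–OH
Conditions: K2CO3, MeOH, 0 °C → rt
Reagents that add atoms: none
Why: Base-catalysed transesterification removes the acetate; with C12 still an acetal there is no lactone that could migrate to O8.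

Step 15
Reactants: 25 cyclic methyl acetal C8 alcohol; 26 angelic acid
Product: 28 cyclic methyl acetal 8-angelate, via mixed anhydride 27 (not isolated)
Conditions: 26, 2,4,6-trichlorobenzoyl chloride, Et3N, toluene, rt; then 25, 80 °C (no DMAP)
Reagents that add atoms: none
Why: Yamaguchi-type mixed-anhydride esterification acylates the hindered C8–OH at the less hindered angeloyl carbonyl; omitting DMAP avoids conjugate-addition-induced isomerisation of the Z-enoate to the tiglate.

Step 16
Reactants: 28 cyclic methyl acetal 8-angelate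
Product: 29 12-lactol (cyclic hemiacetal) 8-angelate
Conditions: AcOH/THF/H2O (3:1:1), 35 °C
Reagents that add atoms: water, O
Why: The 2-methoxytetrahydrofuran acetal hydrolyses under mild aqueous acid much faster than the ketone dioxolane or the TBDPS ether, and the angelate and E-alkene are stable to acetic acid.

Step 17
Reactants: 29 12-lactol
Product: 31 11(13)-methylene lactol, via Mannich base 30 (not isolated)
Conditions: CH2=NMe2+ I− (Eschenmoser's salt), Et3N, CH2Cl2, rt
Reagents that add atoms: N,N-dimethylmethyleneiminium iodide, C=[N+](C)C.[I-]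
Why: Mannich condensation of the open hydroxy-aldehyde form followed by β-elimination of dimethylamine (aldehyde α-methylenation) installs C13 under mild amine conditions that the angelate tolerates, which a lactone-enolate methylenation would not.

Step 18
Reactants: 31 11(13)-methylene lactol
Product: 32 (4S,6R,7S,8R)-8-angeloyloxy-15-(tert-butyldiphenylsilyloxy)germacra-1(10)E,11(13)-dien-12,6-olide 3-ethylene ketal
Conditions: TEMPO (cat.), PhI(OAc)2, CH2Cl2, rt
Reagents that add atoms: none
Why: Oxoammonium oxidation of a lactol to the lactone is selective in the absence of free alcohols and leaves the alkenes and the enoate untouched.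

Step 19
Reactants: 32 protected α-methylene lactone
Product: 33 (4S,6R,7S,8R)-8-angeloyloxy-15-hydroxy-3-oxogermacra-1(10)E,11(13)-dien-12,6-olide
Conditions: 48% aq. HF/MeCN (1:10), 0 °C → rt
Reagents that add atoms: water, O
Why: Dilute aqueous HF cleaves the primary silyl ether and hydrolyses the dioxolane in one operation; it is a weak acid, which should limit migration of the β,γ-alkene into conjugation with C3=O and transannular reactions.

Step 20
Reactants: 33 1(10)-ene
Product: 34 argophyllone B
Conditions: mCPBA, NaHCO3, CH2Cl2, 0 °C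
Reagents that add atoms: 3-chloroperoxybenzoic acid, OOC(=O)c1cccc(Cl)c1
Why: Prilezhaev epoxidation takes the only electron-rich alkene (the enoate and α-methylene lactone are electron-poor); peripheral attack on the germacranolide conformer with C14 on the face of the C8 ester, syn across the E-alkene, should give the trans (1R,10R)-epoxide.

**Compound list**

1 | 1,4-dioxaspiro[4.5]deca-6,9-dien-8-one | O=C1C=CC2(C=C1)OCCO2 | starting material
2 | potassium vinyltrifluoroborate | [K+].C=C[B-](F)(F)F | starting material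
3 | (S)-6-vinyl-1,4-dioxaspiro[4.5]dec-9-en-8-one | C=C[C@@H]1CC(=O)C=CC12OCCO2 | intermediate
4 | (S)-8-oxo-1,4-dioxaspiro[4.5]dec-9-ene-6-carbaldehyde (not isolated) | O=C[C@@H]1CC(=O)C=CC12OCCO2 | intermediate
5 | (S)-6-(hydroxymethyl)-1,4-dioxaspiro[4.5]dec-9-en-8-one | OC[C@@H]1CC(=O)C=CC12OCCO2 | intermediate
6 | (S)-6-[(tert-butyldiphenylsilyloxy)methyl]-1,4-dioxaspiro[4.5]dec-9-en-8-one | CC(C)(C)[Si](c1ccccc1)(c1ccccc1)OC[C@@H]1CC(=O)C=CC12OCCO2 | intermediate
7 | (S)-6-[(tert-butyldiphenylsilyloxy)methyl]-9-iodo-1,4-dioxaspiro[4.5]dec-9-en-8-one | CC(C)(C)[Si](c1ccccc1)(c1ccccc1)OC[C@@H]1CC(=O)C(I)=CC12OCCO2 | intermediate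
8 | isopropenylboronic acid pinacol ester | CC(=C)B1OC(C)(C)C(C)(C)O1 | starting material
9 | (S)-6-[(tert-butyldiphenylsilyloxy)methyl]-9-(prop-1-en-2-yl)-1,4-dioxaspiro[4.5]dec-9-en-8-one | CC(C)(C)[Si](c1ccccc1)(c1ccccc1)OC[C@@H]1CC(=O)C(C(C)=C)=CC12OCCO2 | intermediate
10 | (6S,9R)-6-[(tert-butyldiphenylsilyloxy)methyl]-9-(prop-1-en-2-yl)-1,4-dioxaspiro[4.5]decan-8-one | CC(C)(C)[Si](c1ccccc1)(c1ccccc1)OC[C@@H]1CC(=O)[C@@H](C(C)=C)CC12OCCO2 | intermediate
11 | 4,4-dimethoxybut-1-yne | C#CCC(OC)OC | starting material
12 | lithium 4,4-dimethoxybut-1-yn-1-ide (not isolated) | [Li]C#CCC(OC)OC | intermediate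
13 | chloro(4,4-dimethoxybut-1-yn-1-yl)diphenylsilane (not isolated) | Cl[Si](c1ccccc1)(c1ccccc1)C#CCC(OC)OC | intermediate
14 | (4,4-dimethoxybut-1-yn-1-yl)(isopropoxy)diphenylsilane | CC(C)O[Si](c1ccccc1)(c1ccccc1)C#CCC(OC)OC | intermediate
15 | diisopropoxytitanium η2-complex of 14 (titanacyclopropene, not isolated) | CC(C)O[Ti]1(OC(C)C)C(CC(OC)OC)=C1[Si](OC(C)C)(c1ccccc1)c1ccccc1 | intermediate
16 | oxatitanacyclopentene from 15 and 10 (not isolated) | CC(C)O[Ti]1(OC(C)C)O[C@@]2(C[C@@H](CO[Si](c3ccccc3)(c3ccccc3)C(C)(C)C)C3(OCCO3)C[C@@H]2C(C)=C)C(CC(OC)OC)=C1[Si](OC(C)C)(c1ccccc1)c1ccccc1 | intermediate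
17 | (6S,8R,9R)-8-{(E)-4,4-dimethoxy-1-[isopropoxy(diphenyl)silyl]but-1-en-2-yl}-6-[(tert-butyldiphenylsilyloxy)methyl]-9-(prop-1-en-2-yl)-1,4-dioxaspiro[4.5]decan-8-ol (alkenyl and isopropenyl trans-diequatorial, OH axial) | O[C@]1(/C(CC(OC)OC)=C/[Si](OC(C)C)(c2ccccc2)c2ccccc2)C[C@@H](CO[Si](c2ccccc2)(c2ccccc2)C(C)(C)C)C3(OCCO3)C[C@@H]1C(C)=C | intermediate
18 | potassium alkoxide of 17 (not isolated) | [K+].[O-][C@]1(/C(CC(OC)OC)=C/[Si](OC(C)C)(c2ccccc2)c2ccccc2)C[C@@H](CO[Si](c2ccccc2)(c2ccccc2)C(C)(C)C)C3(OCCO3)C[C@@H]1C(C)=C | intermediate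
19 | potassium C6 enolate of the ten-membered ring (not isolated) | [K+].[O-]\C1=C(CC(OC)OC)/[C@H]([Si](OC(C)C)(c2ccccc2)c2ccccc2)C/C(C)=C/CC3(OCCO3)[C@H](CO[Si](c2ccccc2)(c2ccccc2)C(C)(C)C)C1 | intermediate
20 | (4S,8R)-C6 trimethylsilyl enol ether: ring-E C6=C7 (O cis to C8), C7–CH2CH(OMe)2, C8–SiPh2(O-i-Pr), E-C1=C10, C3 ethylene ketal, C4–CH2OTBDPS | C[Si](C)(C)O\C1=C(CC(OC)OC)/[C@H]([Si](OC(C)C)(c2ccccc2)c2ccccc2)C/C(C)=C/CC3(OCCO3)[C@H](CO[Si](c2ccccc2)(c2ccccc2)C(C)(C)C)C1 | intermediate
21 | (4S,7S,8R)-7-(2,2-dimethoxyethyl)-8-[isopropoxy(diphenyl)silyl]-4-[(tert-butyldiphenylsilyloxy)methyl]-10-methylcyclodec-1(10)E-en-6-one 3-ethylene ketal (H-7 cis to H-8) | O=C1[C@H](CC(OC)OC)[C@H]([Si](OC(C)C)(c2ccccc2)c2ccccc2)C/C(C)=C/CC3(OCCO3)[C@H](CO[Si](c2ccccc2)(c2ccccc2)C(C)(C)C)C1 | intermediate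
22 | (4S,7R,8R)-8-hydroxy ketone (C8–OH with retention) | O=C1[C@H](CC(OC)OC)[C@H](O)C/C(C)=C/CC3(OCCO3)[C@H](CO[Si](c2ccccc2)(c2ccccc2)C(C)(C)C)C1 | intermediate
23 | (4S,6R,7S,8R)-8-acetoxy-6-hydroxy compound (C6–OH anti to C8–OAc) | O[C@H]1[C@H](CC(OC)OC)[C@H](OC(C)=O)C/C(C)=C/CC3(OCCO3)[C@H](CO[Si](c2ccccc2)(c2ccccc2)C(C)(C)C)C1 | intermediate
24 | 6,12-cyclic methyl acetal (trans-fused, C12 anomers), 8-acetate; C4, C6, C7, C8 as in 23 | COC1C[C@H]2[C@H](O1)C[C@@H](CO[Si](c3ccccc3)(c3ccccc3)C(C)(C)C)C3(OCCO3)C/C=C(C)/C[C@H]2OC(C)=O | intermediate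
25 | 6,12-cyclic methyl acetal with free C8–OH | COC1C[C@H]2[C@H](O1)C[C@@H](CO[Si](c3ccccc3)(c3ccccc3)C(C)(C)C)C3(OCCO3)C/C=C(C)/C[C@H]2O | intermediate
26 | angelic acid, (Z)-2-methylbut-2-enoic acid | C/C=C(/C)C(=O)O | starting material
27 | angelic 2,4,6-trichlorobenzoic mixed anhydride (not isolated) | C/C=C(/C)C(=O)OC(=O)c1c(Cl)cc(Cl)cc1Cl | intermediate
28 | 6,12-cyclic methyl acetal 8-angelate | COC1C[C@H]2[C@H](O1)C[C@@H](CO[Si](c3ccccc3)(c3ccccc3)C(C)(C)C)C3(OCCO3)C/C=C(C)/C[C@H]2OC(=O)/C(C)=C\C | intermediate
29 | 12-lactol (cyclic hemiacetal) 8-angelate | OC1C[C@H]2[C@H](O1)C[C@@H](CO[Si](c3ccccc3)(c3ccccc3)C(C)(C)C)C3(OCCO3)C/C=C(C)/C[C@H]2OC(=O)/C(C)=C\C | intermediate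
30 | 11-(dimethylaminomethyl) lactol (Mannich base, not isolated) | OC1C(CN(C)C)[C@H]2[C@H](O1)C[C@@H](CO[Si](c3ccccc3)(c3ccccc3)C(C)(C)C)C3(OCCO3)C/C=C(C)/C[C@H]2OC(=O)/C(C)=C\C | intermediate
31 | 11(13)-methylene lactol | OC1C(=C)[C@H]2[C@H](O1)C[C@@H](CO[Si](c3ccccc3)(c3ccccc3)C(C)(C)C)C3(OCCO3)C/C=C(C)/C[C@H]2OC(=O)/C(C)=C\C | intermediate
32 | (4S,6R,7S,8R)-8-angeloyloxy-15-(tert-butyldiphenylsilyloxy)germacra-1(10)E,11(13)-dien-12,6-olide 3-ethylene ketal | O=C1C(=C)[C@H]2[C@H](O1)C[C@@H](CO[Si](c3ccccc3)(c3ccccc3)C(C)(C)C)C3(OCCO3)C/C=C(C)/C[C@H]2OC(=O)/C(C)=C\C | intermediate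
33 | (4S,6R,7S,8R)-8-angeloyloxy-15-hydroxy-3-oxogermacra-1(10)E,11(13)-dien-12,6-olide | O=C1C(=C)[C@H]2[C@H](O1)C[C@@H](CO)C(=O)C/C=C(C)/C[C@H]2OC(=O)/C(C)=C\C | intermediate
34 | argophyllone B | C=C1C(=O)O[C@@H]2C[C@@H](CO)C(=O)C[C@H]3O[C@]3(C)C[C@@H](OC(=O)/C(C)=C\C)[C@@H]12 | target

**Step count and risks**

Total step count: 20. Longest linear sequence: 19 steps (steps 1–6 and 8–20 from dienone 1); step 7 is the one-step side branch.

Steps most likely to fail:

Step 9. The hindered homoallylic potassium alkoxide may fragment (retro-ene-type cleavage) or react through a boat-like array if the tetrasubstituted alkenyl arm cannot reach the chair, which would erode the E geometry and the chirality transfer to C8; the alkoxide may also attack the alkoxysilane. The fallback is the neutral siloxy-Cope variant, which has no alkoxide. It sets out from 17, which would be silylated (TMSOTf, 2,6-lutidine, CH2Cl2, −78 °C) to the tertiary trimethylsilyl ether F1. Thermolysis of F1 in degassed toluene in a base-washed sealed tube (about 200 °C) should then give silyl enol ether 20 directly through the same chair, and the route continues from 20.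

Step 8. The basic titanium reagent may enolise the α-branched β,γ-unsaturated ketone (returning it, partly as the conjugated isopropylidene isomer), insertion of the hindered ketone may be slow, or equatorial attack may be eroded. The fallback separates formation of the alkenyl nucleophile from the addition. It sets out from 14: the titanium complex 15 would be treated with one equivalent of iodine at −78 °C (iodination at the carbon remote from silicon) and then water (protonation of the α-silyl carbon) to give alkenyl iodide F2, with iodine cis to the vinylic hydrogen. Iodine–lithium exchange (t-BuLi, Et2O, −78 °C) would give alkenyllithium F3, which after transmetalation with anhydrous CeCl3 should add to ketone 10 with little enolisation and return to the route at 17.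

Step 20. The ten-membered ring is conformationally mobile (the C1=C10 unit can rotate), so the peracid may attack both faces of the alkene; the β,γ-epoxy ketone product may also open under base. The fallback replaces substrate control by catalyst control: Shi epoxidation of 33 (fructose-derived ketone catalyst of the enantiomeric series that matches the required face, Oxone, buffered at the lowest workable pH, 0 °C) to give 34 directly. No new compound is involved.

**Further compounds**

F1 | step 9 | trimethylsilyl ether of carbinol 17 | C[Si](C)(C)O[C@]1(/C(CC(OC)OC)=C/[Si](OC(C)C)(c2ccccc2)c2ccccc2)C[C@@H](CO[Si](c2ccccc2)(c2ccccc2)C(C)(C)C)C3(OCCO3)C[C@@H]1C(C)=C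
F2 | step 8 | [(E)-2-iodo-4,4-dimethoxybut-1-en-1-yl](isopropoxy)diphenylsilane (iodine trans to silicon) | I/C(CC(OC)OC)=C/[Si](OC(C)C)(c1ccccc1)c1ccccc1
F3 | step 8 | alkenyllithium from F2 (lithium trans to silicon) | [Li]/C(CC(OC)OC)=C/[Si](OC(C)C)(c1ccccc1)c1ccccc1
F0 | step 20 | none | none
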